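Sunday's run lost 79.9 mM of substrate by 90.0 s, more than the 36 mM of gas that saturates the solution, which looks impossible if each substrate uses one reagent.

| flask | left-handed substrate | right-handed substrate | gas | racemization catalyst | remark | time |
|---|---|---|---|---|---|---|
| Sunday's | 0.74 M | 0.74 M | 36 mM (held) | 0.37 mM | run made earlier |  |
| flask | 0.37 M | 0.37 M | 36 mM (held) | 0.37 mM |  | 8.0 min |

Sunday's run (percent of the left-handed substrate and right-handed substrate together charged)

| time / s | left-handed substrate / % | right-handed substrate / % | left-handed product / % |
|---|---|---|---|
| 10.0 | 49.5 | 50.1 | 0.1 |
| 20.0 | 49.7 | 49.3 | 0 |
| 40.0 | 48.4 | 48.9 | 1.6 |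
| 90.0 | 47.0 | 47.6 | 3.5 |

(each reading ± 0.3 percentage points)

- reagent is single-handed; left-handed substrate and right-handed substrate are mirror images of each other, charged as a racemate, each of them at the stated concentration
- at the start none of the gas is in solution
- an excess is the difference of the two amounts in percent of their sum
- an excess is below zero if the other one leads
- the handed part of reagent does not stay in what it makes, so the products of the two hands are mirror images too

- part of the left-handed substrate and right-handed substrate charged together that has reacted at 8.0 min
- excess of left-handed product over right-handed product in the product at 8.0 min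
- excess of right-handed substrate over left-handed substrate among what is left of the two at 8.0 min

The two numbers fit: the gas is held, reagent can be replaced as it is used, and so you should reckon a flow. Between 10.0 s and 90.0 s, Sunday's readings show substrate used at 0.925 mM s⁻¹. Call θ the time a flask takes to use one saturation load of reagent; these readings put Sunday's θ at 38.9 s.

I take reagent to enter in proportion to its shortfall from saturation and to leave in proportion to reagent times substrate. Then θ is a crossing time plus a use time, and the use time grows as substrate falls. I cannot read the split firmly from readings with a scatter of 0.3 percentage points, so I give each part half of θ, the crossing where neither is the rate-limiting step. This flask starts with half of Sunday's substrate, so θ becomes 58.4 s, which would consume 40.0 % by 8.0 min. Taking the substrate at its mean over the run, θ becomes 68.1 s, and my reckoning gives c near 34.3 %.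

The forecast gave c = 30 % (22 % to 62 %), eP = 28 % and eS = 0.6 %, saying: “The substrate order is untested.”

The flask gives c = 37.8 %, eP = 21.3 % and eS = 6.34 %.

    gas ⇌ reagent, rate k1*(csat - [reagent]) (kL = 0.0510 s⁻¹)
    reagent + right-handed substrate → right-handed product (k = 0.0320 M⁻¹ s⁻¹)
    left-handed substrate + racemization catalyst ⇌ right-handed substrate + racemization catalyst, rate k3*[racemization catalyst]*[left-handed substrate] forward; the back reaction follows from the equilibrium constant (k = 4.20 M⁻¹ s⁻¹)
    reagent + left-handed substrate → left-handed product (k = 0.0530 M⁻¹ s⁻¹)

At 8.00 min this flask holds 0.0260 M of reagent, and reagent is made 1.02 times as fast as it is used, each step taken net. Its reagent stands at 72.3 % of saturation at that moment, and my reckoning of c lies 3.5 points below the flask's.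

The neighbour flask with 0.0015 M of racemization catalyst has no catalyst in θ, so the same reckoning gives 34.3 % again. It reaches c = 37.9 %, with 0.0260 M of reagent at 8.00 min and eS = 2.10 %.

Readings and results stem from a simulated flask from invented constants; the scatter is artificial.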